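## Analysis of the target

Compound 19 is a monocyclic lignan built on a single tetrahydrofuran ring, numbered here O1, C2, C3, C4, C5. C2 carries the 4-hydroxy-3-methoxyphenyl (guaiacyl) ring, C3 the hydroxymethyl carbon C9, C4 the exocyclic carbinol carbon C7' with the 3,4-dihydroxyphenyl ring, and C5 is an unsubstituted methylene. There are four contiguous stereocentres: (2S,3R,4S) in the ring, where the three substituents are all-trans and so in the arrangement that equilibration favours, and (7'R) outside the ring, whose relation to C4 can only be set kinetically. The catechol and guaiacol units oxidise easily and are best kept as benzyl ethers to the end, and the two benzylic C–O bonds on electron-rich rings (C2–O1 and C7'–OH) ionise under acid and can be lost on hydrogenation. The synthesis is hard because the two aryl groups differ, so no dimerisation shortcut exists, and because an acyclic carbinol has to be controlled next to a ring carbon (C4) that is flanked by two branches. The strategy rests on the 1,4-relationship of C9 and C5 across C3–C4: with C9 as an ester and C5 as an aldehyde carbon, C3–C4–C5 is the enolate of a γ-oxo ester, C2–C3 is an aldol bond to an aryl aldehyde, and O1–C5 is the hemiacetal bond that the aldolate closes by itself. A 2-siloxycyclopropane-1-carboxylate whose ester carbon is C3, siloxy carbon C5 and third ring carbon C4 stores this enolate and releases it by C3–C5 cleavage without touching C4.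

## Retrosynthetic reasoning

**19 from 18.** The last disconnection is the three phenolic O–benzyl bonds. Benzyl ethers survive every organoboron, Lewis acid, fluoride and hydride step of the route, and their removal needs no acid or base, which the catechol and the two benzylic C–O bonds would not tolerate. The forward reaction has to cleave three aryl benzyl ethers and leave C2–O1 and C7'–OH alone.

**18 from 17.** C9 is taken back to a methyl ester. The ester is the acceptor that the key step needs, it keeps C3 correctable by enolisation, and it keeps C9 distinct from C7', so that C7' is the only free alcohol or ketone in the late intermediates. The forward step is a plain hydride reduction.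

**17 from 16, 15 and 14.** The (7'R)-carbinol is disconnected to aryl ketone 16, in which the neighbouring C4 centre can direct hydride addition. Ketone 16 is carried through the earlier steps as the silyl-protected (S)-carbinol of 14, released as alcohol 15 and then oxidised. A thioketal would be the classical mask for an aryl ketone, but its sulfur atoms would capture the metal carbenoid of the cyclopropanation (ylide formation, ring expansion) and bind the catalyst. An oxygen ketal on a benzylic, cyclopropyl-substituted carbon would ionise under the Lewis acid of the key step. A bulky silyl ether is inert to both. The (S) configuration is not wanted in the product; it is chosen because it helps the cyclopropanation, and it is corrected afterwards by oxidation and substrate-controlled reduction.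

**14 from 13.** The C5–H bond is taken back to the C5–OH of lactol 13, because C5 leaves the key step at the aldehyde oxidation level. The forward reaction removes the anomeric hydroxyl reductively without opening the ring at the benzylic C2–O1 bond.

**13 from 10 and 11 (key disconnection).** C2–C3 and O1–C5 are cut together. C2–C3 is the one ring C–C bond whose cleavage returns the guaiacyl carbon as a commercial aldehyde (11). Cutting O1–C5 at the same time returns C5 to an aldehyde, which with the C9 ester gives the γ-oxo ester enolate; cyclopropane 10 is its stable equivalent. The gain is convergence, the ring, two skeletal bonds and the C2 and C3 centres in one operation. The forward reaction must cleave the ring bond between the siloxy and ester carbons, add to 11 at C3 on the face away from the C4 substituent, and close through O1.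

**10 from 8 and 9.** The C3–C4 and C3–C5 bonds are cut as a carbene transfer from diazo ester 9 to the enol ether double bond of 8. This is the step that sets C4. The configurations of the ester carbon and of the siloxy carbon of 10 are lost in the key step, so only the face of C4 that receives the carbene matters. Three elements decide it: the chiral catalyst, the preference of the ester for the side away from the branched substituent, and the resident (S)-silyloxy centre. Because that centre is enantiopure, a facial error gives a separable diastereomer instead of an enantiomer.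

**8 from 7, 5, 4, 1 and 2.** The enol ether is the O-silylated enol of aldehyde 7. Aldehyde 7 comes from oxidative cleavage of the terminal alkene of 5 (through diol 6), and 5 from silylation of homoallylic alcohol 4. Alcohol 4 is disconnected at C7'–C4 into aldehyde 1 and allylborane 2 (through borinate 3). The allyl unit supplies C4 and C5, its third carbon is sacrificed, and the reagent sets the (S)-carbinol.

## Alternatives that were turned down

**Alternative 1:** The ring is cut at O1–C5 and O1–C2, with C2 as a lactone carbonyl, so that the ring oxygen is inserted into a prochiral four-membered ketone. The ketone 3-{(R)-[3,4-bis(benzyloxy)phenyl][(tert-butyldimethylsilyl)oxy]methyl}cyclobutan-1-one A1 would be oxidised by a Baeyer–Villiger monooxygenase (flavin enzyme, reduced nicotinamide cofactor, aerobic conditions) to the lactone (4S)-4-{(R)-[3,4-bis(benzyloxy)phenyl][(tert-butyldimethylsilyl)oxy]methyl}oxolan-2-one A2. The enzyme chooses one of the two diastereotopic acyl–CH2 bonds of A1 and so fixes C4.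

- For it: enzymatic desymmetrisation of 3-substituted cyclobutanones such as A1 is a strong way to set a lone β-stereocentre. The medium is neutral and aqueous, so the benzylic silyl ether never meets a Lewis acid, and no diazo compound is needed. In mildness, and probably in the reliability of the control at C4, it is stronger than the chosen route.
- Against it: A2 holds only O1 and C2–C5. The key step forms no C–C bond, and C9, the guaiacyl ring and the C2 and C3 centres must all still be added (hydroxymethylation of the lactone enolate, aryl addition to the lactone carbonyl, reduction of the cyclic oxocarbenium ion). In that reduction hydride should enter anti to the C3 substituent, which places the aryl group cis to it, the wrong C2/C3 relationship. The enzyme must also accept a substrate with two benzyloxy groups and a silyl ether and override the resident C7' centre.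
- Comparison: the chosen strategy closes the ring, joins both halves and sets C2 and C3 in one step from aldehyde 11. Alternative 1 is longer after its key step and leaves C2 to a reaction biased the wrong way.

**Alternative 2:** The cuts are O1–C5 and C4–C5. The homopropargylic alcohol 4-{(1S,2R)-2-[(benzyloxy)methyl]-4-[3,4-bis(benzyloxy)phenyl]-1-hydroxybut-3-yn-1-yl}-2-methoxyphenyl 2,2-dimethylpropanoate A3 condenses with formaldehyde A4 , which supplies C5, under a silyl triflate to an oxocarbenium ion at O1=C5. The aryl alkyne attacks it through C4, the aryl-stabilised vinyl cation at C7' is trapped, and hydrolysis gives the ketone 4-{(2S,3R,4S)-3-[(benzyloxy)methyl]-4-[3,4-bis(benzyloxy)benzoyl]oxolan-2-yl}-2-methoxyphenyl 2,2-dimethylpropanoate A5.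

- For it: in A5 the whole skeleton, the ring and the C7' ketone have arrived in one step with C9 already at the alcohol oxidation level. Only ketone reduction and deprotection remain, so it is clearly stronger than the chosen route in step and oxidation-state economy after the key step. C4 is α to the new ketone and can settle trans.
- Against it: C2 and C3 must both be present, anti and enantiopure, in A3. That moves the stereochemical work into a longer acyclic synthesis that needs three different phenol protecting groups. The unsubstituted oxocarbenium ion from A4 is a hard electrophile beside two electron-rich arenes, so aryl hydroxymethylation competes. The benzylic C2–O1 bond can ionise even with the pivalate tempering the ring. Closure through C7' to a six-membered ring competes with closure through C4.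
- Comparison: the chosen route takes C2 from a commercial aldehyde instead of a stereodefined alkynol and creates C2 and C3 in the ring-forming step under a thermodynamic bias. What it gives up are the later steps that alternative 2 saves.

**Alternative 3:** The ring is cut at C2–C3 only. The vinyl acetal (5R)-2-[4-(benzyloxy)-3-methoxyphenyl]-5-{1-[3,4-bis(benzyloxy)phenyl]ethenyl}-4,5-dihydro-1,3-dioxepine A6 , treated with a silyl triflate, opens at the acetal carbon to an oxocarbenium ion (C2) tethered to an enolate equivalent (C3, with C9 as the enol carbon). C3 attacks C2 and the seven-membered ring contracts to the aldehyde (2S,3S,4R)-2-[4-(benzyloxy)-3-methoxyphenyl]-4-{1-[3,4-bis(benzyloxy)phenyl]ethenyl}oxolane-3-carbaldehyde A7.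

- For it: C2–C3 forms intramolecularly, so two components cannot cross-react. C9 emerges in A7 as an aldehyde, one reduction from the target. C7' is masked as a 1-arylvinyl group that is indifferent to Lewis acids, a better spectator in the key step than the benzylic silyl ether of 10.
- Against it: A6 is not a simple precursor. It needs the C4 centre with its 1-arylvinyl group, enantiopure, in a ring whose enol ether is normally made by double-bond migration from the allylic acetal. The C4 hydrogen is then allylic twice over, and migration into conjugation with the styrene would erase the centre. Under kinetic conditions (tight ion pair) the contraction tends to give the 2,3-cis aldehyde; C3 can be epimerised afterwards, C2 cannot. The alkene of A7 must later be cleaved to the ketone beside electron-rich arenes, and a C9 aldehyde is configurationally less robust than an ester.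
- Comparison: both strategies make C2–C3 from an oxocarbenium/enolate pair. The chosen one uses two commercial aldehydes and a cyclopropane made in five steps, closes O1–C5 in the same operation, and has the all-trans isomer as its thermodynamic sink.

Key step: step 6

Assumption: reagent 2 and diazo ester 9 are taken as purchasable catalogue reagents, and the target atom labels O1, C2–C5, C7' and C9 are used for all intermediates.

## Route

Step 1
Reactants: 1 3,4-bis(benzyloxy)benzaldehyde; 2 (−)-B-allyldiisopinocampheylborane, (−)-Ipc2B(allyl), the antipode derived from (+)-α-pinene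
Product: 4 (S)-1-[3,4-bis(benzyloxy)phenyl]but-3-en-1-ol, via diisopinocampheylborinate ester 3 (not isolated)
Conditions: Et2O, −78 °C; then NaOH, H2O2, 0 °C to rt
Reagents that add atoms: none
Why: Brown allylboration through a chair-like six-membered transition state; the isopinocampheyl groups of the (+)-α-pinene-derived reagent leave the Si face of the carbonyl open, which for an aryl aldehyde should give the (S)-carbinol. Oxidative work-up cleaves borinate 3.

Step 2
Reactants: 4 (S)-1-[3,4-bis(benzyloxy)phenyl]but-3-en-1-ol
Product: 5 {[(S)-1-[3,4-bis(benzyloxy)phenyl]but-3-en-1-yl]oxy}triisopropylsilane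
Conditions: TIPSOTf, 2,6-lutidine, CH2Cl2, 0 °C to rt
Reagents that add atoms: triisopropylsilyl trifluoromethanesulfonate, CC(C)[Si](C(C)C)(C(C)C)OS(=O)(=O)C(F)(F)F
Why: Silylation of a secondary benzylic alcohol with a silyl triflate and a hindered pyridine base. The triisopropylsilyl ether is a poor Lewis base that should survive TiCl4 and BF3·OEt2 at low temperature, and its bulk shields one face of the later enol ether.

Step 3
Reactants: 5 {[(S)-1-[3,4-bis(benzyloxy)phenyl]but-3-en-1-yl]oxy}triisopropylsilane
Product: 7 (S)-3-[3,4-bis(benzyloxy)phenyl]-3-[(triisopropylsilyl)oxy]propanal, via vicinal diol 6 (not isolated)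
Conditions: OsO4 (cat.), NaIO4, 2,6-lutidine, dioxane/H2O, rt
Reagents that add atoms: osmium tetroxide, O=[Os](=O)(=O)=O; sodium periodate, [Na+].[O-]I(=O)(=O)=O
Why: Lemieux–Johnson oxidation: catalytic dihydroxylation of the terminal alkene to diol 6 and periodate cleavage in the same flask. The electron-rich arenes, benzyl ethers and silyl ether are not touched, and 2,6-lutidine keeps the medium neutral so that the β-silyloxy aldehyde does not eliminate.

Step 4
Reactants: 7 (S)-3-[3,4-bis(benzyloxy)phenyl]-3-[(triisopropylsilyl)oxy]propanal
Product: 8 {[(1Z,3S)-3-[3,4-bis(benzyloxy)phenyl]-3-[(triisopropylsilyl)oxy]prop-1-en-1-yl]oxy}trimethylsilane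
Conditions: TMSCl, NaI, Et3N (excess), MeCN, rt
Reagents that add atoms: chlorotrimethylsilane, C[Si](C)(C)Cl
Why: Soft enolisation: iodotrimethylsilane formed in the flask activates the aldehyde and triethylamine removes the α-proton, so no strong base is present to expel the β-silyloxy group, and the excess amine keeps the silyl iodide from ionising the benzylic ether. The (Z)-isomer should predominate; the geometry only decides the configuration of the siloxy carbon of 10, which the key step erases, so any (E)-isomer is carried along.

Step 5
Reactants: 8 {[(1Z,3S)-3-[3,4-bis(benzyloxy)phenyl]-3-[(triisopropylsilyl)oxy]prop-1-en-1-yl]oxy}trimethylsilane; 9 methyl diazoacetate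
Product: 10 methyl (1S,2S,3S)-3-{(S)-[3,4-bis(benzyloxy)phenyl][(triisopropylsilyl)oxy]methyl}-2-[(trimethylsilyl)oxy]cyclopropane-1-carboxylate
Conditions: (CuOTf)2·C6H6 (cat.), (R,R)-tBu-box [2,2'-(propane-2,2-diyl)bis((4R)-4-tert-butyl-4,5-dihydrooxazole)], CH2Cl2, 0 °C to rt, 9 added slowly
Reagents that add atoms: none
Why: Copper-carbenoid cyclopropanation of an electron-rich enol ether, stereospecific at the double bond. By analogy with terminal alkenes the (R,R)-ligand should give the (1S) ester carbon, the ester takes the side away from the branched substituent, and the silyloxy group of the (S)-centre (allylic hydrogen in the alkene plane) covers the opposite face, so all three elements point to the (3S) carbon, the future C4. A facial error gives a separable diastereomer, not the enantiomer, and the substrate has no sulfur or basic nitrogen to trap the carbenoid.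

Step 6
Reactants: 10 methyl (1S,2S,3S)-3-{(S)-[3,4-bis(benzyloxy)phenyl][(triisopropylsilyl)oxy]methyl}-2-[(trimethylsilyl)oxy]cyclopropane-1-carboxylate; 11 4-(benzyloxy)-3-methoxybenzaldehyde
Product: 13 methyl (2S,3S,4R)-2-[4-(benzyloxy)-3-methoxyphenyl]-4-{(S)-[3,4-bis(benzyloxy)phenyl][(triisopropylsilyl)oxy]methyl}-5-hydroxyoxolane-3-carboxylate (both C5 epimers), via O-trimethylsilyl lactol 12 (not isolated)
Conditions: TiCl4, CH2Cl2, −78 °C (TiCl4 pre-complexed with 11); then aq. NaHCO3
Reagents that add atoms: none
Why: This is the Lewis-acid-mediated addition of a 2-siloxycyclopropanecarboxylate to an aldehyde (a homologous Mukaiyama aldol, formally a [3+2] annulation), a reaction type established for this class of donor–acceptor cyclopropanes. The ester-bearing ring carbon C3 attacks the TiCl4-bound aldehyde 11 while the C3–C5 bond, polarised by the siloxy donor and the ester acceptor, breaks; this forms C2–C3 and leaves C5 as a silyl oxocarbenium ion. The titanium aldolate oxygen then adds to that cation (5-exo-trig with respect to the C5=O+ bond) and closes the oxolane through O1–C5 as O-silyl lactol 12, which the aqueous work-up hydrolyses to 13. C4 is not part of the bond that breaks and keeps the configuration set in step 5. C3 is controlled by the C4 substituent: the aldehyde approaches the opening ring (or the derived titanium enolate) on the face opposite the branched silyloxybenzyl group, so C3/C4 is trans. C2 is set in an open transition state with the aryl group away from the ester, and because the titanium aldolate of an electron-rich benzaldehyde forms reversibly, the most stable all-trans isomer should accumulate; C5 is formed without control and is removed in step 7. The step needs regioselective cleavage of the donor–acceptor bond, which the push–pull substitution secures, and survival of the benzylic silyl ether, for which the poor basicity and bulk of the triisopropylsilyl group, −78 °C and pre-complexation of TiCl4 with the aldehyde are relied on.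

Step 7
Reactants: 13 methyl (2S,3S,4R)-2-[4-(benzyloxy)-3-methoxyphenyl]-4-{(S)-[3,4-bis(benzyloxy)phenyl][(triisopropylsilyl)oxy]methyl}-5-hydroxyoxolane-3-carboxylate
Product: 14 methyl (2S,3S,4S)-2-[4-(benzyloxy)-3-methoxyphenyl]-4-{(S)-[3,4-bis(benzyloxy)phenyl][(triisopropylsilyl)oxy]methyl}oxolane-3-carboxylate
Conditions: Et3SiH, BF3·OEt2, CH2Cl2, −78 to −40 °C; aq. NaHCO3
Reagents that add atoms: none
Why: Ionic hydrogenation of a lactol, known for lactols of this origin: BF3·OEt2 ionises the anomeric C5–OH to the cyclic oxocarbenium ion and the silane delivers hydride to C5, where no stereocentre arises. At low temperature the acetal-level C5–O bond should ionise far faster than the benzylic C2–O1 and C7'–OSi bonds, and the ester is inert.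

Step 8
Reactants: 14 methyl (2S,3S,4S)-2-[4-(benzyloxy)-3-methoxyphenyl]-4-{(S)-[3,4-bis(benzyloxy)phenyl][(triisopropylsilyl)oxy]methyl}oxolane-3-carboxylate
Product: 15 methyl (2S,3S,4S)-2-[4-(benzyloxy)-3-methoxyphenyl]-4-{(S)-[3,4-bis(benzyloxy)phenyl](hydroxy)methyl}oxolane-3-carboxylate
Conditions: Bu4NF, AcOH, THF, 0 °C to rt
Reagents that add atoms: none
Why: Fluoride cleavage of the silyl ether, buffered with acetic acid so that the ester α-centre C3 and the β-alkoxy ester do not meet free alkoxide. Lactonisation of the new C7'–OH onto the C3 ester would need a trans-fused bicyclo[3.3.0] system and is not expected.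

Step 9
Reactants: 15 methyl (2S,3S,4S)-2-[4-(benzyloxy)-3-methoxyphenyl]-4-{(S)-[3,4-bis(benzyloxy)phenyl](hydroxy)methyl}oxolane-3-carboxylate
Product: 16 methyl (2S,3S,4S)-2-[4-(benzyloxy)-3-methoxyphenyl]-4-[3,4-bis(benzyloxy)benzoyl]oxolane-3-carboxylate
Conditions: Dess–Martin periodinane, CH2Cl2, 0 °C to rt
Reagents that add atoms: none
Why: Dess–Martin oxidation of the only free alcohol under near-neutral conditions. C4 becomes α to a ketone but already has the trans arrangement that equilibration would favour.

Step 10
Reactants: 16 methyl (2S,3S,4S)-2-[4-(benzyloxy)-3-methoxyphenyl]-4-[3,4-bis(benzyloxy)benzoyl]oxolane-3-carboxylate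
Product: 17 methyl (2S,3S,4S)-2-[4-(benzyloxy)-3-methoxyphenyl]-4-{(R)-[3,4-bis(benzyloxy)phenyl](hydroxy)methyl}oxolane-3-carboxylate
Conditions: LiBH(s-Bu)3, THF, −78 °C; then H2O
Reagents that add atoms: none
Why: Substrate-controlled hydride addition (Felkin–Anh): the C3 branch, which carries the ester and adjoins C2, stands perpendicular to the carbonyl as the large group, the C5 methylene lies next to the carbonyl oxygen, and the bulky borohydride enters anti to C3 past the C4 hydrogen, which corresponds to the (7'R)-alcohol. At −78 °C the methyl ester should not be reduced.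

Step 11
Reactants: 17 methyl (2S,3S,4S)-2-[4-(benzyloxy)-3-methoxyphenyl]-4-{(R)-[3,4-bis(benzyloxy)phenyl](hydroxy)methyl}oxolane-3-carboxylate
Product: 18 (R)-[3,4-bis(benzyloxy)phenyl]{(3S,4R,5S)-5-[4-(benzyloxy)-3-methoxyphenyl]-4-(hydroxymethyl)oxolan-3-yl}methanol
Conditions: LiAlH4, THF, 0 °C; then H2O
Reagents that add atoms: none
Why: Hydride reduction of the methyl ester to the primary alcohol C9–OH. Benzyl ethers and the oxolane are inert, and afterwards no stereocentre remains next to a carbonyl.

Step 12
Reactants: 18 (R)-[3,4-bis(benzyloxy)phenyl]{(3S,4R,5S)-5-[4-(benzyloxy)-3-methoxyphenyl]-4-(hydroxymethyl)oxolan-3-yl}methanol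
Product: 19 4-[(R)-hydroxy{(3S,4R,5S)-5-(4-hydroxy-3-methoxyphenyl)-4-(hydroxymethyl)oxolan-3-yl}methyl]benzene-1,2-diol
Conditions: H2 (1 atm), Pd/C, EtOAc/MeOH, rt, inert work-up
Reagents that add atoms: none
Why: Hydrogenolysis of the three aryl benzyl ethers. Under neutral conditions ArO–CH2Ph bonds should cleave faster than the benzylic C2–O1 ether and the C7' alcohol, so the reaction is stopped once the third benzyl group is gone.

## Compound list

1 | 3,4-bis(benzyloxy)benzaldehyde | O=Cc1ccc(OCc2ccccc2)c(OCc2ccccc2)c1 | starting material
2 | (−)-B-allyldiisopinocampheylborane, (−)-Ipc2B(allyl) | C=CCB([C@@H]1C[C@@H]2C[C@H]([C@H]1C)C2(C)C)[C@@H]1C[C@@H]2C[C@H]([C@H]1C)C2(C)C | starting material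
3 | (S)-1-[3,4-bis(benzyloxy)phenyl]but-3-en-1-yl diisopinocampheylborinate | C=CC[C@H](OB([C@@H]1C[C@@H]2C[C@H]([C@H]1C)C2(C)C)[C@@H]1C[C@@H]2C[C@H]([C@H]1C)C2(C)C)c1ccc(OCc2ccccc2)c(OCc2ccccc2)c1 | intermediate
4 | (S)-1-[3,4-bis(benzyloxy)phenyl]but-3-en-1-ol | C=CC[C@H](O)c1ccc(OCc2ccccc2)c(OCc2ccccc2)c1 | intermediate
5 | {[(S)-1-[3,4-bis(benzyloxy)phenyl]but-3-en-1-yl]oxy}triisopropylsilane | C=CC[C@H](O[Si](C(C)C)(C(C)C)C(C)C)c1ccc(OCc2ccccc2)c(OCc2ccccc2)c1 | intermediate
6 | (4S)-4-[3,4-bis(benzyloxy)phenyl]-4-[(triisopropylsilyl)oxy]butane-1,2-diol (both C2 epimers) | OCC(O)C[C@H](O[Si](C(C)C)(C(C)C)C(C)C)c1ccc(OCc2ccccc2)c(OCc2ccccc2)c1 | intermediate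
7 | (S)-3-[3,4-bis(benzyloxy)phenyl]-3-[(triisopropylsilyl)oxy]propanal | O=CC[C@H](O[Si](C(C)C)(C(C)C)C(C)C)c1ccc(OCc2ccccc2)c(OCc2ccccc2)c1 | intermediate
8 | {[(1Z,3S)-3-[3,4-bis(benzyloxy)phenyl]-3-[(triisopropylsilyl)oxy]prop-1-en-1-yl]oxy}trimethylsilane (expected major isomer; any 1E isomer is carried along) | C[Si](C)(C)O/C=C\[C@H](O[Si](C(C)C)(C(C)C)C(C)C)c1ccc(OCc2ccccc2)c(OCc2ccccc2)c1 | intermediate
9 | methyl diazoacetate | COC(=O)C=[N+]=[N-] | starting material
10 | methyl (1S,2S,3S)-3-{(S)-[3,4-bis(benzyloxy)phenyl][(triisopropylsilyl)oxy]methyl}-2-[(trimethylsilyl)oxy]cyclopropane-1-carboxylate (ester trans to both other substituents; the C2 epimer from the 1E enol ether is equally usable) | COC(=O)[C@@H]1[C@@H](O[Si](C)(C)C)[C@H]1[C@H](O[Si](C(C)C)(C(C)C)C(C)C)c1ccc(OCc2ccccc2)c(OCc2ccccc2)c1 | intermediate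
11 | 4-(benzyloxy)-3-methoxybenzaldehyde | COc1cc(C=O)ccc1OCc1ccccc1 | starting material
12 | methyl (2S,3S,4R)-2-[4-(benzyloxy)-3-methoxyphenyl]-4-{(S)-[3,4-bis(benzyloxy)phenyl][(triisopropylsilyl)oxy]methyl}-5-[(trimethylsilyl)oxy]oxolane-3-carboxylate (both C5 epimers) | COc1cc([C@H]2OC(O[Si](C)(C)C)[C@@H]([C@H](O[Si](C(C)C)(C(C)C)C(C)C)c3ccc(OCc4ccccc4)c(OCc4ccccc4)c3)[C@@H]2C(=O)OC)ccc1OCc1ccccc1 | intermediate
13 | methyl (2S,3S,4R)-2-[4-(benzyloxy)-3-methoxyphenyl]-4-{(S)-[3,4-bis(benzyloxy)phenyl][(triisopropylsilyl)oxy]methyl}-5-hydroxyoxolane-3-carboxylate (all-trans at C2, C3, C4; both C5 epimers) | COc1cc([C@H]2OC(O)[C@@H]([C@H](O[Si](C(C)C)(C(C)C)C(C)C)c3ccc(OCc4ccccc4)c(OCc4ccccc4)c3)[C@@H]2C(=O)OC)ccc1OCc1ccccc1 | intermediate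
14 | methyl (2S,3S,4S)-2-[4-(benzyloxy)-3-methoxyphenyl]-4-{(S)-[3,4-bis(benzyloxy)phenyl][(triisopropylsilyl)oxy]methyl}oxolane-3-carboxylate | COc1cc([C@H]2OC[C@@H]([C@H](O[Si](C(C)C)(C(C)C)C(C)C)c3ccc(OCc4ccccc4)c(OCc4ccccc4)c3)[C@@H]2C(=O)OC)ccc1OCc1ccccc1 | intermediate
15 | methyl (2S,3S,4S)-2-[4-(benzyloxy)-3-methoxyphenyl]-4-{(S)-[3,4-bis(benzyloxy)phenyl](hydroxy)methyl}oxolane-3-carboxylate | COc1cc([C@H]2OC[C@@H]([C@H](O)c3ccc(OCc4ccccc4)c(OCc4ccccc4)c3)[C@@H]2C(=O)OC)ccc1OCc1ccccc1 | intermediate
16 | methyl (2S,3S,4S)-2-[4-(benzyloxy)-3-methoxyphenyl]-4-[3,4-bis(benzyloxy)benzoyl]oxolane-3-carboxylate | COc1cc([C@H]2OC[C@@H](C(=O)c3ccc(OCc4ccccc4)c(OCc4ccccc4)c3)[C@@H]2C(=O)OC)ccc1OCc1ccccc1 | intermediate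
17 | methyl (2S,3S,4S)-2-[4-(benzyloxy)-3-methoxyphenyl]-4-{(R)-[3,4-bis(benzyloxy)phenyl](hydroxy)methyl}oxolane-3-carboxylate | COc1cc([C@H]2OC[C@@H]([C@@H](O)c3ccc(OCc4ccccc4)c(OCc4ccccc4)c3)[C@@H]2C(=O)OC)ccc1OCc1ccccc1 | intermediate
18 | (R)-[3,4-bis(benzyloxy)phenyl]{(3S,4R,5S)-5-[4-(benzyloxy)-3-methoxyphenyl]-4-(hydroxymethyl)oxolan-3-yl}methanol | COc1cc([C@H]2OC[C@@H]([C@@H](O)c3ccc(OCc4ccccc4)c(OCc4ccccc4)c3)[C@@H]2CO)ccc1OCc1ccccc1 | intermediate
19 | 4-[(R)-hydroxy{(3S,4R,5S)-5-(4-hydroxy-3-methoxyphenyl)-4-(hydroxymethyl)oxolan-3-yl}methyl]benzene-1,2-diol | COc1cc([C@H]2OC[C@@H]([C@@H](O)c3ccc(O)c(O)c3)[C@@H]2CO)ccc1O | target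

## Step count and least certain steps

Total: 12 steps. Longest linear sequence: 12 steps, from 1 to 19; compounds 2, 9 and 11 enter as purchased.

**Step 6 (key step).** Three processes are the most likely to go wrong. The C7'–O bond may ionise under TiCl4, because before ring cleavage this carbon is both benzylic to an electron-rich ring and cyclopropylcarbinylic. The bis(benzyloxy)phenyl ring may capture the C5 oxocarbenium ion in a Friedel–Crafts closure. Control at C3 and C2 may be incomplete if the aldol step does not equilibrate. The fallback avoids the Lewis acid altogether and sets out from 10. Deprotonation at the ester carbon with LiN(i-Pr)2 in THF at −78 °C and addition of 11 should give the aldol adduct methyl 1-{[4-(benzyloxy)-3-methoxyphenyl](hydroxy)methyl}-3-{(S)-[3,4-bis(benzyloxy)phenyl][(triisopropylsilyl)oxy]methyl}-2-[(trimethylsilyl)oxy]cyclopropane-1-carboxylate F1 as a mixture at the two new centres. Et3N·3HF in THF then removes the trimethylsilyl group of F1 , the cyclopropanolate opens to the γ-oxo ester, and the hydroxy aldehyde closes to lactol 13, where the fallback rejoins the route. Both operations are known for this class of cyclopropanes. If C2/C3 isomers are carried into 14, NaOMe in MeOH should funnel them to the all-trans ester through enolisation and reversible β-alkoxide elimination and re-addition.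

**Step 5.** Carbene transfer to a hindered 1,2-disubstituted enol ether may be slow, so that carbene dimerisation takes over, and the facial selectivity may be poor if ligand and resident centre do not cooperate. The fallback sets out from 8 and changes the control element. Rh2(OAc)4 (cat.) in CH2Cl2 with slow addition of 9 gives a more reactive, achiral carbenoid, and the facial choice then rests on the (S)-silyloxy centre alone. The main unwanted ring diastereomer, methyl (1R,2R,3R)-3-{(S)-[3,4-bis(benzyloxy)phenyl][(triisopropylsilyl)oxy]methyl}-2-[(trimethylsilyl)oxy]cyclopropane-1-carboxylate F2 , would form beside 10; F2 is removed by chromatography on triethylamine-deactivated silica gel. The fallback rejoins the route at 10.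

**Step 7.** Ionisation may occur at the benzylic positions instead of only at C5: ring opening at C2–O1 with loss of the C2 configuration, or reductive loss of the C7' silyloxy group. The fallback sets out from 13 and uses no Lewis acid. NaBH4 in MeOH at 0 °C reduces the open hydroxy-aldehyde form to the diol methyl (2S,3S,4S)-2-{(S)-[4-(benzyloxy)-3-methoxyphenyl](hydroxy)methyl}-4-[3,4-bis(benzyloxy)phenyl]-3-(hydroxymethyl)-4-[(triisopropylsilyl)oxy]butanoate F3 , which is used at once. A Mitsunobu cyclodehydration of F3 (PPh3, DIAD, THF) activates the primary C5–OH, and the C2 hydroxyl closes the ether without breaking the C2–O bond, giving 14, where the fallback rejoins the route.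

**Step 10.** The facial selectivity of hydride addition may be insufficient, because the two ring branches at C4 differ less than a textbook large/medium pair. The fallback sets out from 15 and inverts the existing (S)-carbinol instead of creating the centre by reduction. A Mitsunobu reaction (PPh3, DIAD, 4-nitrobenzoic acid, THF, low temperature to suppress ionisation of the electron-rich benzylic position) should give the inverted ester (R)-[3,4-bis(benzyloxy)phenyl]{(3S,4S,5S)-5-[4-(benzyloxy)-3-methoxyphenyl]-4-(methoxycarbonyl)oxolan-3-yl}methyl 4-nitrobenzoate F4. K2CO3 in MeOH then cleaves the nitrobenzoate of F4 and releases 17, where the fallback rejoins the route; steps 9 and 10 are bypassed.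

**Step 12.** Over-reduction is the risk: hydrogenolysis of the C7'–OH bond, which becomes doubly activated once the para oxygen is free, or of C2–O1. The fallback sets out from 16 and removes the benzyl groups before the C7' carbinol exists. H2 and Pd/C should give the triphenol ketone methyl (2S,3S,4S)-4-(3,4-dihydroxybenzoyl)-2-(4-hydroxy-3-methoxyphenyl)oxolane-3-carboxylate F5. Noyori transfer hydrogenation of F5 with RuCl[(R,R)-TsDPEN](p-cymene) in HCO2H/Et3N then sets C7' under reagent control and should give the carbinol methyl (2S,3S,4S)-4-[(R)-(3,4-dihydroxyphenyl)(hydroxy)methyl]-2-(4-hydroxy-3-methoxyphenyl)oxolane-3-carboxylate F6. Excess LiBH4 in THF reduces the ester of F6 and gives 19, where the fallback reaches the end of the route.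

## Further compounds

F1 | step 6 | methyl 1-{[4-(benzyloxy)-3-methoxyphenyl](hydroxy)methyl}-3-{(S)-[3,4-bis(benzyloxy)phenyl][(triisopropylsilyl)oxy]methyl}-2-[(trimethylsilyl)oxy]cyclopropane-1-carboxylate (C2 and C3 as in 10; mixture at C1 and at the new carbinol carbon) | COC(=O)C1(C(O)c2ccc(OCc3ccccc3)c(OC)c2)[C@@H](O[Si](C)(C)C)[C@H]1[C@H](O[Si](C(C)C)(C(C)C)C(C)C)c1ccc(OCc2ccccc2)c(OCc2ccccc2)c1
F2 | step 5 | methyl (1R,2R,3R)-3-{(S)-[3,4-bis(benzyloxy)phenyl][(triisopropylsilyl)oxy]methyl}-2-[(trimethylsilyl)oxy]cyclopropane-1-carboxylate | COC(=O)[C@H]1[C@H](O[Si](C)(C)C)[C@@H]1[C@H](O[Si](C(C)C)(C(C)C)C(C)C)c1ccc(OCc2ccccc2)c(OCc2ccccc2)c1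
F3 | step 7 | methyl (2S,3S,4S)-2-{(S)-[4-(benzyloxy)-3-methoxyphenyl](hydroxy)methyl}-4-[3,4-bis(benzyloxy)phenyl]-3-(hydroxymethyl)-4-[(triisopropylsilyl)oxy]butanoate | COc1cc([C@@H](O)[C@@H](C(=O)OC)[C@@H](CO)[C@H](O[Si](C(C)C)(C(C)C)C(C)C)c3ccc(OCc4ccccc4)c(OCc4ccccc4)c3)ccc1OCc1ccccc1
F4 | step 10 | (R)-[3,4-bis(benzyloxy)phenyl]{(3S,4S,5S)-5-[4-(benzyloxy)-3-methoxyphenyl]-4-(methoxycarbonyl)oxolan-3-yl}methyl 4-nitrobenzoate | COc1cc([C@H]2OC[C@@H]([C@@H](OC(=O)c5ccc(cc5)[N+](=O)[O-])c3ccc(OCc4ccccc4)c(OCc4ccccc4)c3)[C@@H]2C(=O)OC)ccc1OCc1ccccc1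
F5 | step 12 | methyl (2S,3S,4S)-4-(3,4-dihydroxybenzoyl)-2-(4-hydroxy-3-methoxyphenyl)oxolane-3-carboxylate | COc1cc([C@H]2OC[C@@H](C(=O)c3ccc(O)c(O)c3)[C@@H]2C(=O)OC)ccc1O
F6 | step 12 | methyl (2S,3S,4S)-4-[(R)-(3,4-dihydroxyphenyl)(hydroxy)methyl]-2-(4-hydroxy-3-methoxyphenyl)oxolane-3-carboxylate | COc1cc([C@H]2OC[C@@H]([C@@H](O)c3ccc(O)c(O)c3)[C@@H]2C(=O)OC)ccc1O
A1 | alternative 1 | 3-{(R)-[3,4-bis(benzyloxy)phenyl][(tert-butyldimethylsilyl)oxy]methyl}cyclobutan-1-one | O=C1CC(C1)[C@@H](O[Si](C)(C)C(C)(C)C)c1ccc(OCc2ccccc2)c(OCc2ccccc2)c1
A2 | alternative 1 | (4S)-4-{(R)-[3,4-bis(benzyloxy)phenyl][(tert-butyldimethylsilyl)oxy]methyl}oxolan-2-one | O=C1OC[C@@H]([C@@H](O[Si](C)(C)C(C)(C)C)c2ccc(OCc3ccccc3)c(OCc3ccccc3)c2)C1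
A3 | alternative 2 | 4-{(1S,2R)-2-[(benzyloxy)methyl]-4-[3,4-bis(benzyloxy)phenyl]-1-hydroxybut-3-yn-1-yl}-2-methoxyphenyl 2,2-dimethylpropanoate | COc1cc([C@@H](O)[C@@H](COCc2ccccc2)C#Cc2ccc(OCc3ccccc3)c(OCc3ccccc3)c2)ccc1OC(=O)C(C)(C)C
A4 | alternative 2 | formaldehyde | C=O
A5 | alternative 2 | 4-{(2S,3R,4S)-3-[(benzyloxy)methyl]-4-[3,4-bis(benzyloxy)benzoyl]oxolan-2-yl}-2-methoxyphenyl 2,2-dimethylpropanoate | COc1cc([C@H]2OC[C@@H](C(=O)c3ccc(OCc4ccccc4)c(OCc4ccccc4)c3)[C@@H]2COCc5ccccc5)ccc1OC(=O)C(C)(C)C
A6 | alternative 3 | (5R)-2-[4-(benzyloxy)-3-methoxyphenyl]-5-{1-[3,4-bis(benzyloxy)phenyl]ethenyl}-4,5-dihydro-1,3-dioxepine (both C2 epimers) | COc1cc(C2OC[C@@H](C(=C)c3ccc(OCc4ccccc4)c(OCc4ccccc4)c3)C=CO2)ccc1OCc1ccccc1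
A7 | alternative 3 | (2S,3S,4R)-2-[4-(benzyloxy)-3-methoxyphenyl]-4-{1-[3,4-bis(benzyloxy)phenyl]ethenyl}oxolane-3-carbaldehyde | COc1cc([C@H]2OC[C@@H](C(=C)c3ccc(OCc4ccccc4)c(OCc4ccccc4)c3)[C@@H]2C=O)ccc1OCc1ccccc1
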